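**Retrosynthetic overview**
1. Remangiflavanone B comes from its 5,2',4'-tri-MOM ether by mild acid removal of the three acetals.
2. Rings A and C of that ether are built in one pot. A two-carbon lithium ynolate (C8–C8a, already carrying the side chain) is merged with a 4-MOMO-6-styryl-2-pyranone, which supplies C7–C6–C5–C4a, C4–C3–C2 and ring B. The pyranone ring is sacrificed.
3. Ring order: B (bought), then A (ynolate acylation, ring opening, ketene capture, aromatisation to a chalcone with a single free ortho-OH), then C (catalyst-controlled oxa-Michael that sets 2S; only the 8-alkyl isomer can form).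
4. The ynolate comes from a terminal alkyne, which comes from (R)-limonene (ring-alkene cleavage, CHO to C≡CH, C=O to C=CH2). Limonene C4 is the side-chain (R) centre and limonene C2 becomes C8.
5. The styrylpyranone comes from triacetic acid lactone and 2,4-dihydroxybenzaldehyde (MOM protection, vinylogous aldol condensation).

Assumption: the SMILES is read as the (2S)-flavanone with a (2R)-5-methyl-2-(prop-1-en-2-yl)hex-5-en-1-yl group at C8, and commercial (R)-(+)-limonene is taken as enantiopure.

**Step 1**
Reactants: 1 (R)-(+)-limonene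
Product: 3 (3R)-6-oxo-3-(prop-1-en-2-yl)heptanal, via secondary ozonide 2 (not isolated)
Conditions: O3 (1.0 equiv), CH2Cl2, -78 °C; then Me2S, -78 °C to rt
Reagents that add atoms: ozone, [O-][O+]=O
Why: Chemoselective ozonolysis (Criegee mechanism, reductive work-up): the trisubstituted ring alkene is much more electron-rich than the 1,1-disubstituted isopropenyl group, so one equivalent of ozone cleaves only the ring, and the untouched C4 centre of limonene becomes C3 (R) of 3.

**Step 2**
Reactants: 3 (3R)-6-oxo-3-(prop-1-en-2-yl)heptanal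
Product: 4 (5R)-5-(prop-1-en-2-yl)oct-7-yn-2-one
Conditions: Ohira-Bestmann reagent (1.2 equiv, premixed with K2CO3), K2CO3 (2 equiv), MeOH, 0 °C to rt
Reagents that add atoms: dimethyl (1-diazo-2-oxopropyl)phosphonate, CC(=O)C(=[N+]=[N-])P(=O)(OC)OC
Why: Ohira-Bestmann variant of the Seyferth-Gilbert homologation: the diazophosphonate anion made in situ olefinates the aldehyde far faster than the dialkyl ketone, the diazoalkene loses N2 with a 1,2-H shift to give the terminal alkyne, and the β-stereocentre cannot epimerise.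

**Step 3**
Reactants: 4 (5R)-5-(prop-1-en-2-yl)oct-7-yn-2-one
Product: 5 (5R)-2-methyl-5-(prop-1-en-2-yl)oct-1-en-7-yne
Conditions: Ph3PCH3Br (1.4 equiv), KOt-Bu (1.3 equiv), THF, 0 °C to rt
Reagents that add atoms: methyltriphenylphosphonium bromide, C[P+](c1ccccc1)(c1ccccc1)c1ccccc1.[Br-]
Why: Wittig methylenation of the methyl ketone; the ylide does not deprotonate the alkyne irreversibly and the stereocentre is remote from any acidic position.

**Step 4**
Reactants: 6 4-hydroxy-6-methyl-2H-pyran-2-one (triacetic acid lactone)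
Product: 7 4-(methoxymethoxy)-6-methyl-2H-pyran-2-one
Conditions: MOMCl (1.2 equiv), K2CO3, DMF, 0 °C to rt
Reagents that add atoms: chloromethyl methyl ether, COCCl
Why: Williamson-type O-alkylation of the vinylogous acid: the hard electrophile reacts at the 4-oxygen and keeps the 2-pyranone tautomer, and this oxygen becomes the blocked O5 of the flavanone.

**Step 5**
Reactants: 8 2,4-dihydroxybenzaldehyde
Product: 9 2,4-bis(methoxymethoxy)benzaldehyde
Conditions: NaH (2.4 equiv), MOMCl (2.4 equiv), DMF, 0 °C to rt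
Reagents that add atoms: chloromethyl methyl ether, COCCl
Why: Double Williamson-type O-alkylation; NaH also frees the chelated 2-OH, so both phenols are capped as base-stable acetals.

**Step 6**
Reactants: 7 4-(methoxymethoxy)-6-methyl-2H-pyran-2-one; 9 2,4-bis(methoxymethoxy)benzaldehyde
Product: 13 6-[(E)-2-[2,4-bis(methoxymethoxy)phenyl]ethenyl]-4-(methoxymethoxy)-2H-pyran-2-one, via lithiated pyranone 10 (not isolated), via lithium aldolate 11 (not isolated), via benzylic mesylate 12 (not isolated)
Conditions: LiHMDS (1.1 equiv), THF, -78 °C; 9; then MsCl (1.3 equiv), -78 to 0 °C; then DBU (2.5 equiv), 0 °C to rt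
Reagents that add atoms: none
Why: Vinylogous aldol addition of the 6-methyl dienolate, then mesylation and E1cB/E1 elimination (aldol condensation); conjugation to both rings gives the E-alkene, and non-nucleophilic bases avoid exchange of the 4-alkoxy group.

**Step 7**
Reactants: 5 (5R)-2-methyl-5-(prop-1-en-2-yl)oct-1-en-7-yne; 13 6-[(E)-2-[2,4-bis(methoxymethoxy)phenyl]ethenyl]-4-(methoxymethoxy)-2H-pyran-2-one
Product: 18 (2S)-2-[2,4-bis(methoxymethoxy)phenyl]-7-hydroxy-5-(methoxymethoxy)-8-[(2R)-5-methyl-2-(prop-1-en-2-yl)hex-5-en-1-yl]-2,3-dihydro-4H-chromen-4-one, via lithium acetylide 14 (not isolated), via lithium ynolate 15 (not isolated), via acylketene enolate 16 (not isolated), via chalcone 17 (not isolated)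
Conditions: n-BuLi (1.0 equiv), THF, -78 °C; t-BuOOLi (0.95 equiv, from t-BuOOH + LiHMDS), -78 to 0 °C; 13 (0.9 equiv), -78 °C to rt; AcOH (2.2 equiv), -78 °C, filter, solvent switch to PhMe without purification; quinidine-derived 9-epi-amino 3,5-(CF3)2C6H3-thiourea (10 mol %), -20 °C
Reagents that add atoms: tert-butyl hydroperoxide, CC(C)(C)OO
Why: Proposed new method: the known oxidation of a lithium acetylide with t-BuOOLi gives ynolate 15, whose hard Li-bound carbon adds 1,2 to the lactone carbonyl of 13; the adduct expels the vinylogous enolate (a far better leaving group than the alkoxide of an ordinary ester) to give acylketene enolate 16, whose cis-locked C4a carbanion closes on the ketene carbon (six-ring Claisen-type C-acylation) and tautomerises to phloroglucinol ring A of 17 as its dianion, which stays open in strong base; the closest known reaction types are tandem ynolate addition/Dieckmann cascades, carbanion-induced ring opening and re-aromatisation of 4-alkoxy-2-pyranones, and the biomimetic tetraketide Claisen cyclisation; the ynolate oxygen ends up as the only free ortho-phenol (O5 is MOM-blocked, O7 is para), so ring C can close only to the 8-alkyl isomer; after neutralisation the bifunctional thiourea (quinuclidine on the phenol, thiourea on the enone C=O; intramolecular asymmetric oxa-Michael addition as known for activated 2'-hydroxychalcones) delivers oxygen to the Si face of Cβ to set 2S, the 6'-alkoxy group making closure fast and practically irreversible at -20 °C; the side-chain centre is a spectator, so any 2R product is a diastereomer that chromatography can remove.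

**Step 8**
Reactants: 18 (2S)-2-[2,4-bis(methoxymethoxy)phenyl]-7-hydroxy-5-(methoxymethoxy)-8-[(2R)-5-methyl-2-(prop-1-en-2-yl)hex-5-en-1-yl]-2,3-dihydro-4H-chromen-4-one
Product: 19 remangiflavanone B
Conditions: HCl (1.25 M in MeOH), 0 to 35 °C
Reagents that add atoms: none
Why: Acid-catalysed transacetalisation (MOM solvolysis) under base-free conditions: the chelated 5-OMOM goes first and the aryl acetals follow, while keeping at or below 35 °C protects the C2–O bond and both 1,1-disubstituted alkenes; no stereocentre is touched and retro-oxa-Michael racemisation needs base.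

**Compound list**
1 | (R)-(+)-limonene, (4R)-1-methyl-4-(prop-1-en-2-yl)cyclohex-1-ene | CC1=CC[C@@H](CC1)C(C)=C | starting material
2 | secondary ozonide, 1-methyl-4-(prop-1-en-2-yl)-7,8,9-trioxabicyclo[4.2.1]nonane (isopropenyl centre as in 1) | CC12CC[C@@H](C(C)=C)CC(OO1)O2 | intermediate
3 | (3R)-6-oxo-3-(prop-1-en-2-yl)heptanal | CC(=O)CC[C@H](CC=O)C(=C)C | intermediate
4 | (5R)-5-(prop-1-en-2-yl)oct-7-yn-2-one | CC(=O)CC[C@H](CC#C)C(=C)C | intermediate
5 | (5R)-2-methyl-5-(prop-1-en-2-yl)oct-1-en-7-yne | C=C(C)CC[C@H](CC#C)C(=C)C | intermediate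
6 | 4-hydroxy-6-methyl-2H-pyran-2-one | CC1=CC(O)=CC(=O)O1 | starting material
7 | 4-(methoxymethoxy)-6-methyl-2H-pyran-2-one | CC1=CC(OCOC)=CC(=O)O1 | intermediate
8 | 2,4-dihydroxybenzaldehyde | O=Cc1ccc(O)cc1O | starting material
9 | 2,4-bis(methoxymethoxy)benzaldehyde | O=Cc1ccc(OCOC)cc1OCOC | intermediate
10 | 6-(lithiomethyl)-4-(methoxymethoxy)-2H-pyran-2-one | [Li]CC1=CC(OCOC)=CC(=O)O1 | intermediate
11 | lithium 1-[2,4-bis(methoxymethoxy)phenyl]-2-[4-(methoxymethoxy)-2-oxo-2H-pyran-6-yl]ethanolate (racemic) | [Li+].[O-]C(CC1=CC(OCOC)=CC(=O)O1)c1ccc(OCOC)cc1OCOC | intermediate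
12 | 1-[2,4-bis(methoxymethoxy)phenyl]-2-[4-(methoxymethoxy)-2-oxo-2H-pyran-6-yl]ethyl methanesulfonate (racemic) | CS(=O)(=O)OC(CC1=CC(OCOC)=CC(=O)O1)c1ccc(OCOC)cc1OCOC | intermediate
13 | 6-[(E)-2-[2,4-bis(methoxymethoxy)phenyl]ethenyl]-4-(methoxymethoxy)-2H-pyran-2-one | O=C1C=C(OCOC)C=C(/C=C/c2ccc(OCOC)cc2OCOC)O1 | intermediate
14 | lithium acetylide of 5 | C=C(C)CC[C@H](CC#C[Li])C(=C)C | intermediate
15 | lithium (4R)-7-methyl-4-(prop-1-en-2-yl)oct-7-en-1-yn-1-olate | C=C(C)CC[C@H](CC#C[O-])C(=C)C.[Li+] | intermediate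
16 | ring-opened acylketene lithium enolate (ketene carbon = C8a, enolate carbon = C4a) | C=C(C)CC[C@H](CC(=C=O)C(=O)/C=C(OCOC)\C=C(/[O-])\C=C\c1ccc(OCOC)cc1OCOC)C(=C)C.[Li+] | intermediate
17 | (E)-3-[2,4-bis(methoxymethoxy)phenyl]-1-{2,4-dihydroxy-6-(methoxymethoxy)-3-[(2R)-5-methyl-2-(prop-1-en-2-yl)hex-5-en-1-yl]phenyl}prop-2-en-1-one | C=C(C)CC[C@H](Cc1c(O)cc(OCOC)c(C(=O)/C=C/c2ccc(OCOC)cc2OCOC)c1O)C(=C)C | intermediate
18 | (2S)-2-[2,4-bis(methoxymethoxy)phenyl]-7-hydroxy-5-(methoxymethoxy)-8-[(2R)-5-methyl-2-(prop-1-en-2-yl)hex-5-en-1-yl]-2,3-dihydro-4H-chromen-4-one | C=C(C)CC[C@H](Cc1c(O)cc(OCOC)c2c1O[C@H](c1ccc(OCOC)cc1OCOC)CC2=O)C(=C)C | intermediate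
19 | remangiflavanone B, (2S)-2-(2,4-dihydroxyphenyl)-5,7-dihydroxy-8-[(2R)-5-methyl-2-(prop-1-en-2-yl)hex-5-en-1-yl]-2,3-dihydro-4H-chromen-4-one | C=C(C)CC[C@H](Cc1c(O)cc(O)c2c1O[C@H](c1ccc(O)cc1O)CC2=O)C(=C)C | target

**Totals**
Total step count: 8.
Longest linear sequence: 5 steps (1, 2, 3, 7, 8).

**Three steps most likely to fail**

Step 7 is the riskiest.
- The ynolate may olefinate the lactone carbonyl or add in a conjugate sense instead of transferring the acyl group.
- The chalcone lacks the extra ester that normally activates substrates for this catalyst, so the diastereoselectivity may be low. The free 4'-OH may also tie up the amine.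
- The sense of induction is assigned by analogy and must be checked by CD. The quinine-derived pseudoenantiomer gives the other epimer.

The fallback sets out from ynolate 15 and pyranone 13 and comes back at 18. Ynolate 15 is quenched with HCl/MeOH, and ketene methanolysis gives methyl (4R)-7-methyl-4-(prop-1-en-2-yl)oct-7-enoate F5. The LDA enolate of this ester is acylated by the lactone carbonyl of 13 at -78 °C and gives the open-chain tetraketide ester methyl (4E,8E)-9-[2,4-bis(methoxymethoxy)phenyl]-5-(methoxymethoxy)-2-[(2R)-5-methyl-2-(prop-1-en-2-yl)hex-5-en-1-yl]-3,7-dioxonona-4,8-dienoate F6. KOt-Bu in THF brings about the classical Claisen cyclisation of this ester to chalcone 17. The chalcone is closed without a chiral catalyst (NaOAc, EtOH, reflux) to the C2-epimeric flavanone mixture F7. Asymmetric transfer hydrogenation with RuCl(p-cymene)[(R,R)-TsDPEN] in HCO2H/Et3N, run to about half conversion, reduces the matched 2R epimer to the cis-(2R,4R)-flavan-4-ol F8. Compound 18 is left unreduced and is separated on silica.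

Step 2 carries the next risk. The 1,6-keto aldehyde can undergo intramolecular aldol condensation to an acetylcyclopentene under K2CO3/MeOH before it is homologated.

The fallback sets out from 3 and comes back at ynolate 15, so the ynolate oxygen comes from a carboxyl group and no peroxide oxidation is needed. Pinnick oxidation (NaClO2, NaH2PO4, 2-methyl-2-butene) gives (3R)-6-oxo-3-(prop-1-en-2-yl)heptanoic acid F1. Wittig methylenation of its carboxylate (Ph3P=CH2, 2.2 equiv) gives (3R)-6-methyl-3-(prop-1-en-2-yl)hept-6-enoic acid F2. MeI/K2CO3 gives the methyl ester F3. LiCHBr2 (from CH2Br2 and LiTMP) at -78 °C converts F3 into (4R)-1,1-dibromo-7-methyl-4-(prop-1-en-2-yl)oct-7-en-2-one F4, held as its enolate with LiHMDS. n-BuLi with warming then triggers the Kowalski rearrangement to 15, which is used directly in step 7.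

Step 8 is the third risk. Brønsted acid can add MeOH to the 1,1-disubstituted alkenes or isomerise them, close a chroman with the 7-OH, or ionise the very electron-rich benzylic C2–O bond and erode 2S.

The fallback sets out from 18 and comes back at 19. It replaces protic solvolysis by a buffered silyl-transfer sequence. TMSOTf with 2,2'-bipyridyl in MeCN at 0 °C to rt turns each aryl acetal into an aryl silyl ether and caps the 7-OH, giving the tetrakis(trimethylsilyl) ether of remangiflavanone B F9. This ether is cleaved at neutral pH with H2O/MeOH at rt to 19.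

**Further compounds**
F1 | step 2 | (3R)-6-oxo-3-(prop-1-en-2-yl)heptanoic acid | CC(=O)CC[C@H](CC(=O)O)C(=C)C
F2 | step 2 | (3R)-6-methyl-3-(prop-1-en-2-yl)hept-6-enoic acid | C=C(C)CC[C@H](CC(=O)O)C(=C)C
F3 | step 2 | methyl (3R)-6-methyl-3-(prop-1-en-2-yl)hept-6-enoate | C=C(C)CC[C@H](CC(=O)OC)C(=C)C
F4 | step 2 | (4R)-1,1-dibromo-7-methyl-4-(prop-1-en-2-yl)oct-7-en-2-one | C=C(C)CC[C@H](CC(=O)C(Br)Br)C(=C)C
F5 | step 7 | methyl (4R)-7-methyl-4-(prop-1-en-2-yl)oct-7-enoate | C=C(C)CC[C@H](CCC(=O)OC)C(=C)C
F6 | step 7 | methyl (4E,8E)-9-[2,4-bis(methoxymethoxy)phenyl]-5-(methoxymethoxy)-2-[(2R)-5-methyl-2-(prop-1-en-2-yl)hex-5-en-1-yl]-3,7-dioxonona-4,8-dienoate (C2 epimers) | C=C(C)CC[C@H](CC(C(=O)OC)C(=O)/C=C(OCOC)\CC(=O)/C=C/c1ccc(OCOC)cc1OCOC)C(=C)C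
F7 | step 7 | C2-epimeric mixture of 18 | C=C(C)CC[C@H](Cc1c(O)cc(OCOC)c2c1OC(c1ccc(OCOC)cc1OCOC)CC2=O)C(=C)C
F8 | step 7 | (2R,4R)-2-[2,4-bis(methoxymethoxy)phenyl]-5-(methoxymethoxy)-8-[(2R)-5-methyl-2-(prop-1-en-2-yl)hex-5-en-1-yl]chromane-4,7-diol | C=C(C)CC[C@H](Cc1c(O)cc(OCOC)c2c1O[C@@H](c1ccc(OCOC)cc1OCOC)C[C@H]2O)C(=C)C
F9 | step 8 | 5,7,2',4'-tetrakis(trimethylsilyl) ether of remangiflavanone B | C=C(C)CC[C@H](Cc1c(O[Si](C)(C)C)cc(O[Si](C)(C)C)c2c1O[C@H](c1ccc(O[Si](C)(C)C)cc1O[Si](C)(C)C)CC2=O)C(=C)C
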